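**Retrosynthetic overview**

1. Numbering (spiro[5.5]undecane): ring A = C1(CMe2)–C2(Br)–C3(OH)–C4–C5(=CH2)–C6, ring B = C6–C7–C8(Br)–C9(Me)(Cl)–C10–C11. Late disconnections: C3–OH from the C3 ketone (hydride); C5=CH2 by deconjugation of a 5-methyl-4-en-3-one; C2–Br by α′-bromination; C8–Br/C9–Cl by anti bromochlorination of a C8=C9 alkene.
2. The C8=C9(Me) alkene and the configuration of C6 come from a symmetric C9 ketone by enantioselective deprotonation, triflation and Negishi methylation; the enone comes from a spiro vinylogous ester by Stork–Danheiser transposition.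
3. Ring B: one-flask double alkylation of the dimedone vinylogous ester (12 carbons) with a C7–C11 diiodide (C9 as ketal) at the future spiro carbon: C6–C7 first, then ring closure at C6–C11 (C7 and C11 are equivalent by symmetry until step 6).
4. Enabling feature: ring A is the dimedone pattern (gem-dimethyl C1, functions on C3 and C5 in a 1,3-relation) in which C6 is the only α′-carbon, flanked by C5 and C1; in ring B, C9 lies para to C6, so a symmetric five-carbon unit fits.
5. Order of rings: ring A is present from the start (dimedone); ring B is closed in the key step.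

Key step: step 4

Assumption: the sense of the enantioselective deprotonation in step 6 is taken from the 4-tert-butylcyclohexanone model with the C1 arm as the equatorial group; should the (6R)-triflate form, the enantiomeric (R,R)-amide is used.

**Route**

Step 1
Reactants: 1 dimedone (5,5-dimethylcyclohexane-1,3-dione)
Product: 2 5,5-dimethyl-3-(2-methylpropoxy)cyclohex-2-en-1-one
Conditions: i-BuOH, TsOH·H2O (cat.), toluene, reflux, azeotropic removal of water
Reagents that add atoms: 2-methylpropan-1-ol, CC(C)CO
Why: Acid-catalysed condensation of the enolised 1,3-dione with the alcohol under azeotropic removal of water (vinylogous esterification) is a standard route to such enol ethers, and because dimedone is symmetric only one product can form.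

Step 2
Reactants: 3 1,5-dichloropentan-3-one
Product: 4 2,2-bis(2-chloroethyl)-1,3-dioxolane
Conditions: HOCH2CH2OH, TsOH·H2O (cat.), toluene, reflux, azeotropic removal of water
Reagents that add atoms: ethane-1,2-diol, OCCO
Why: Acid-catalysed ketalisation protects the ketone so that the β-halo ketone cannot lose hydrogen halide to a vinyl ketone under the strongly basic conditions of step 4.

Step 3
Reactants: 4 2,2-bis(2-chloroethyl)-1,3-dioxolane
Product: 5 2,2-bis(2-iodoethyl)-1,3-dioxolane
Conditions: NaI, 2-butanone, reflux
Reagents that add atoms: sodium iodide, [Na+].[I-]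
Why: Finkelstein halide exchange, driven by the precipitation of NaCl, converts both primary chlorides into iodides that alkylate a lithium enolate at low temperature.

Step 4
Reactants: 2 5,5-dimethyl-3-(2-methylpropoxy)cyclohex-2-en-1-one; 5 2,2-bis(2-iodoethyl)-1,3-dioxolane
Product: 7 1,1-dimethyl-3-(2-methylpropoxy)spiro[5.5]undec-3-ene-5,9-dione 9-(ethane-1,2-diyl ketal), via mono-alkylated iodide 6 (not isolated)
Conditions: LiN(i-Pr)2 (1.05 equiv), THF, −78 °C; 5 (1.1 equiv), DMPU, −78 → 0 °C; dilution; LiN(i-Pr)2 (1.2 equiv), −78 °C → rt
Reagents that add atoms: none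
Why: LiN(i-Pr)2 removes a proton of 2 only at C6, the single α′-position lying between the carbonyl carbon and the gem-dimethyl carbon, and the enolate displaces one primary iodide of 5 in an SN2 alkylation to give 6. A second charge of base regenerates the now fully substituted α′-enolate, which closes ring B by a 6-exo-tet SN2 displacement of the remaining iodide, so that the second C6–CH2 bond (C6–C11) and the quaternary spiro carbon next to the gem-dimethyl carbon are made in the same flask from two fragments of similar size. The closest known reaction type is the spiroannulation of cyclic vinylogous esters with α,ω-dihalides (Stork–Danheiser alkylation chemistry). No stereocentre arises, because the two ring-B arms are identical and 7 keeps a mirror plane, so the configuration of C6 is left to step 6. The step needs C- over O-alkylation and α′- over γ-deprotonation, which the lithium enolate in THF/DMPU and the greater kinetic acidity of the proton next to the carbonyl group should secure, while a γ-dienolate cannot reach the iodide through an unstrained ring. Intermolecular bis-alkylation is held back by the near-stoichiometric amount of 5 and by dilution before the second deprotonation.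

Step 5
Reactants: 7 1,1-dimethyl-3-(2-methylpropoxy)spiro[5.5]undec-3-ene-5,9-dione 9-(ethane-1,2-diyl ketal)
Product: 8 1,1,5-trimethylspiro[5.5]undec-4-ene-3,9-dione
Conditions: MeLi, CeCl3, THF, −78 °C; then 2 M HCl, THF, rt
Reagents that add atoms: methyllithium, [Li]C; water, O
Why: Stork–Danheiser transposition: the organocerium reagent adds 1,2 to the hindered vinylogous-ester carbonyl C5 without enolisation, and aqueous acid then ionises the tertiary allylic alcohol, hydrolyses the enol ether to the C3 ketone with the double bond at C4=C5 and cleaves the dioxolane, the product still being achiral.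

Step 6
Reactants: 8 1,1,5-trimethylspiro[5.5]undec-4-ene-3,9-dione
Product: 10 (6S)-1,1,5-trimethyl-3-oxospiro[5.5]undeca-4,8-dien-9-yl trifluoromethanesulfonate, via lithium enolate 9 (not isolated)
Conditions: (S,S)-bis(1-phenylethyl)amine, n-BuLi, LiCl, THF, −78 °C; 8, −100 °C; then PhNTf2, −78 °C → rt
Reagents that add atoms: N-phenylbis(trifluoromethanesulfonimide), O=S(=O)(N(c1ccccc1)S(=O)(=O)C(F)(F)F)C(F)(F)F
Why: Enantioselective deprotonation of a prochiral 4,4-disubstituted cyclohexanone by a chiral lithium amide base followed by O-triflation of the enolate: in the ring-B chair that keeps the quaternary C1 equatorial and the trigonal C5 axial the base removes one of the two enantiotopic axial α-protons (that on C8), which fixes C6 as (S), while the ring-A enone should react more slowly because its only sp3 α-protons (on C2) are neopentylic.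

Step 7
Reactants: 10 (6S)-1,1,5-trimethyl-3-oxospiro[5.5]undeca-4,8-dien-9-yl trifluoromethanesulfonate
Product: 11 (6S)-1,1,5,9-tetramethylspiro[5.5]undeca-4,8-dien-3-one
Conditions: MeZnCl, Pd(PPh3)4 (cat.), THF, 50 °C
Reagents that add atoms: methylzinc chloride, C[Zn]Cl
Why: Negishi cross-coupling of the enol triflate replaces oxygen by methyl without moving the double bond, and the organozinc reagent leaves the enone untouched, so the C8=C9 alkene with the C9 methyl group is obtained with the C6 configuration intact.

Step 8
Reactants: 11 (6S)-1,1,5,9-tetramethylspiro[5.5]undeca-4,8-dien-3-one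
Product: 13 (2R,6R)-2-bromo-1,1,5,9-tetramethylspiro[5.5]undeca-4,8-dien-3-one, via silyl dienol ether 12 (not isolated)
Conditions: LiN(i-Pr)2, Me3SiCl, THF, −78 °C; then NBS, −78 → 0 °C
Reagents that add atoms: N-bromosuccinimide, O=C1CCC(=O)N1Br
Why: Kinetic α′-deprotonation of the enone (C2 carries its only sp3 protons next to the carbonyl group) and bromination of the cross-conjugated silyl enol ether, which is far more nucleophilic than the ring-B alkene, place bromine on C2, and this centre, which stays epimerisable through the enol until step 12, is expected to settle with bromine equatorial and trans to the axial C6–C11 bond (2R).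

Step 9
Reactants: 13 (2R,6R)-2-bromo-1,1,5,9-tetramethylspiro[5.5]undeca-4,8-dien-3-one
Product: 14 (2R,6R,8R,9R)-2,8-dibromo-9-chloro-1,1,5,9-tetramethylspiro[5.5]undec-4-en-3-one
Conditions: NBS, HCl (4 M in dioxane), CH2Cl2, −78 → −30 °C
Reagents that add atoms: N-bromosuccinimide, O=C1CCC(=O)N1Br; hydrogen chloride, Cl
Why: Electrophilic anti bromochlorination of a trisubstituted alkene by bromine chloride made in the flask: with the trigonal C5 axial and the quaternary C1 equatorial on the ring-B half-chair, the C5 methyl group covers the alkene face syn to C5, so that bromine should add to C8 from the face syn to C1 and chloride should open the bromonium ion at the tertiary C9 from the opposite face, which sets (8R,9R) with both halogens equatorial, while the electron-poor enone double bond does not compete.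

Step 10
Reactants: 14 (2R,6R,8R,9R)-2,8-dibromo-9-chloro-1,1,5,9-tetramethylspiro[5.5]undec-4-en-3-one
Product: 15 (2R,6R,8R,9R)-2,8-dibromo-9-chloro-1,1,9-trimethyl-5-methylidenespiro[5.5]undec-3-en-3-yl acetate
Conditions: Ac2O, HClO4 (cat.), EtOAc, 0 °C → rt
Reagents that add atoms: acetic anhydride, CC(=O)OC(C)=O
Why: Acid-catalysed enol acetylation under equilibrating conditions should give the extended dienyl acetate, because the only γ-hydrogens are those of the C5 methyl group (C6 is quaternary) and acid-catalysed enolisation towards the bromine-bearing C2 is disfavoured, so the double bond moves to the exocyclic position.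

Step 11
Reactants: 15 (2R,6R,8R,9R)-2,8-dibromo-9-chloro-1,1,9-trimethyl-5-methylidenespiro[5.5]undec-3-en-3-yl acetate
Product: 17 (2R,6R,8R,9R)-2,8-dibromo-9-chloro-1,1,9-trimethyl-5-methylidenespiro[5.5]undecan-3-one, via lithium dienolate 16 (not isolated)
Conditions: MeLi (2.1 equiv), THF, −78 °C; then AcOH, −78 °C
Reagents that add atoms: none
Why: Cleavage of the enol acetate by methyllithium releases the lithium dienolate regiospecifically, and kinetic protonation of this extended enolate at its α-carbon C4 gives the β,γ-unsaturated ketone with the exocyclic methylene group (deconjugation by kinetic protonation of a dienolate).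

Step 12
Reactants: 17 (2R,6R,8R,9R)-2,8-dibromo-9-chloro-1,1,9-trimethyl-5-methylidenespiro[5.5]undecan-3-one
Product: 18 (2R,3S,6R,8R,9R)-2,8-dibromo-9-chloro-1,1,9-trimethyl-5-methylidenespiro[5.5]undecan-3-ol
Conditions: i-Bu2AlH, CH2Cl2, −78 °C; aqueous KNaC4H4O6 work-up
Reagents that add atoms: none
Why: Diastereoselective 1,2-reduction of the α-bromo ketone by a bulky aluminium hydride: the axial methyl group on C1 blocks the axial trajectory, so hydride should enter equatorially and leave the hydroxyl group axial and cis to the equatorial bromine (3S), while the non-basic reagent spares the halides and the β,γ-alkene.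

**Compound list**

1 | dimedone (5,5-dimethylcyclohexane-1,3-dione) | CC1(C)CC(=O)CC(=O)C1 | starting material
2 | 5,5-dimethyl-3-(2-methylpropoxy)cyclohex-2-en-1-one | CC(C)COC1=CC(=O)CC(C)(C)C1 | intermediate
3 | 1,5-dichloropentan-3-one | ClCCC(=O)CCCl | starting material
4 | 2,2-bis(2-chloroethyl)-1,3-dioxolane | ClCCC1(CCCl)OCCO1 | intermediate
5 | 2,2-bis(2-iodoethyl)-1,3-dioxolane | ICCC1(CCI)OCCO1 | intermediate
6 | 6-[2-[2-(2-iodoethyl)-1,3-dioxolan-2-yl]ethyl]-5,5-dimethyl-3-(2-methylpropoxy)cyclohex-2-en-1-one (racemic, not isolated) | CC(C)COC1=CC(=O)C(CCC2(CCI)OCCO2)C(C)(C)C1 | intermediate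
7 | 1,1-dimethyl-3-(2-methylpropoxy)spiro[5.5]undec-3-ene-5,9-dione 9-(ethane-1,2-diyl ketal) (achiral) | O=C1C=C(OCC(C)C)CC(C)(C)C12CCC3(CC2)OCCO3 | intermediate
8 | 1,1,5-trimethylspiro[5.5]undec-4-ene-3,9-dione (achiral) | CC1=CC(=O)CC(C)(C)C12CCC(=O)CC2 | intermediate
9 | lithium (6S)-1,1,5-trimethyl-3-oxospiro[5.5]undeca-4,8-dien-9-olate (not isolated) | CC1=CC(=O)CC(C)(C)[C@@]12CCC(O[Li])=CC2 | intermediate
10 | (6S)-1,1,5-trimethyl-3-oxospiro[5.5]undeca-4,8-dien-9-yl trifluoromethanesulfonate | CC1=CC(=O)CC(C)(C)[C@@]12CCC(OS(=O)(=O)C(F)(F)F)=CC2 | intermediate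
11 | (6S)-1,1,5,9-tetramethylspiro[5.5]undeca-4,8-dien-3-one | CC1=CC(=O)CC(C)(C)[C@@]12CCC(C)=CC2 | intermediate
12 | (6R)-trimethyl[(1,1,5,9-tetramethylspiro[5.5]undeca-2,4,8-trien-3-yl)oxy]silane (not isolated) | CC1=CC(O[Si](C)(C)C)=CC(C)(C)[C@@]12CCC(C)=CC2 | intermediate
13 | (2R,6R)-2-bromo-1,1,5,9-tetramethylspiro[5.5]undeca-4,8-dien-3-one | CC1=CC(=O)[C@H](Br)C(C)(C)[C@@]12CCC(C)=CC2 | intermediate
14 | (2R,6R,8R,9R)-2,8-dibromo-9-chloro-1,1,5,9-tetramethylspiro[5.5]undec-4-en-3-one | CC1=CC(=O)[C@H](Br)C(C)(C)[C@@]12CC[C@@](C)(Cl)[C@H](Br)C2 | intermediate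
15 | (2R,6R,8R,9R)-2,8-dibromo-9-chloro-1,1,9-trimethyl-5-methylidenespiro[5.5]undec-3-en-3-yl acetate | C=C1C=C(OC(C)=O)[C@H](Br)C(C)(C)[C@@]12CC[C@@](C)(Cl)[C@H](Br)C2 | intermediate
16 | lithium (2R,6R,8R,9R)-2,8-dibromo-9-chloro-1,1,9-trimethyl-5-methylidenespiro[5.5]undec-3-en-3-olate (not isolated) | C=C1C=C(O[Li])[C@H](Br)C(C)(C)[C@@]12CC[C@@](C)(Cl)[C@H](Br)C2 | intermediate
17 | (2R,6R,8R,9R)-2,8-dibromo-9-chloro-1,1,9-trimethyl-5-methylidenespiro[5.5]undecan-3-one | C=C1CC(=O)[C@H](Br)C(C)(C)[C@@]12CC[C@@](C)(Cl)[C@H](Br)C2 | intermediate
18 | (2R,3S,6R,8R,9R)-2,8-dibromo-9-chloro-1,1,9-trimethyl-5-methylidenespiro[5.5]undecan-3-ol | C=C1C[C@H](O)[C@H](Br)C(C)(C)[C@@]12CC[C@@](C)(Cl)[C@H](Br)C2 | target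

**Step count and risks**

Total steps: 12. Longest linear sequence: 11 steps (steps 2 to 12, from 1,5-dichloropentan-3-one); the dimedone branch (step 1) joins at step 4.

The three steps most likely to fail:

1. Step 9 (bromochlorination). What may go wrong: formation of the bromonium ion on the alkene face syn to C5, or chloride delivery that is not cleanly anti, either of which erodes the C8/C9 configuration; elimination to allylic halides may also compete. Fallback: the bromonium ion is opened by water instead of chloride, and chloride is brought in afterwards. Setting out from 13, NBS in aqueous acetone at 0 °C should give the trans bromohydrin (2R,6R,8R,9R)-2,8-dibromo-9-hydroxy-1,1,5,9-tetramethylspiro[5.5]undec-4-en-3-one F1, at which stage diastereomers can be separated. HCl in CH2Cl2 should then exchange the tertiary hydroxyl group for chloride with retention through the bromonium ion (neighbouring-group participation), and the route is rejoined at 14.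

2. Step 6 (enantioselective deprotonation). What may go wrong: incomplete discrimination between the enantiotopic C8 and C10 protons, and competing deprotonation of the ring-A enone at C2, both of which lower the enantiomeric purity of everything that follows. Fallback: the desymmetrisation is moved forward to a ketone that carries no enone. Setting out from 7, selective hydrolysis of the dioxolane (pyridinium p-toluenesulfonate, wet acetone) should give the keto vinylogous ester 1,1-dimethyl-3-(2-methylpropoxy)spiro[5.5]undec-3-ene-5,9-dione F2. Deprotonation with the chiral lithium amide and trapping with PhNTf2 should give the enol triflate (6S)-1,1-dimethyl-3-(2-methylpropoxy)-5-oxospiro[5.5]undeca-3,8-dien-9-yl trifluoromethanesulfonate F3. Negishi methylation should give (6S)-1,1,9-trimethyl-3-(2-methylpropoxy)spiro[5.5]undeca-3,8-dien-5-one F4, and MeLi/CeCl3 followed by aqueous HCl rejoins the route at 11.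

3. Step 11 (kinetic deconjugation). What may go wrong: protonation of the dienolate at its γ-carbon or re-enolisation after protonation, which moves the double bond back into conjugation, and loss of bromide from the α′-bromo dienolate. Fallback: the β,γ-unsaturated ketone is trapped by reduction as it forms. Setting out from 15, NaBH4 in ethanol/THF at 0 °C should cleave the enol acetate and reduce the ketone before it can conjugate, giving (2R,6R,8R,9R)-2,8-dibromo-9-chloro-1,1,9-trimethyl-5-methylidenespiro[5.5]undecan-3-ol as a mixture of C3 epimers F5. Dess–Martin oxidation should return the β,γ-unsaturated ketone without isomerisation, and the route is rejoined at 17.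

Further compounds
F1 | step 9 | (2R,6R,8R,9R)-2,8-dibromo-9-hydroxy-1,1,5,9-tetramethylspiro[5.5]undec-4-en-3-one | CC1=CC(=O)[C@H](Br)C(C)(C)[C@@]12CC[C@@](C)(O)[C@H](Br)C2
F2 | step 6 | 1,1-dimethyl-3-(2-methylpropoxy)spiro[5.5]undec-3-ene-5,9-dione | CC(C)COC1=CC(=O)C2(CCC(=O)CC2)C(C)(C)C1
F3 | step 6 | (6S)-1,1-dimethyl-3-(2-methylpropoxy)-5-oxospiro[5.5]undeca-3,8-dien-9-yl trifluoromethanesulfonate | O=C1C=C(OCC(C)C)CC(C)(C)[C@@]12CCC(OS(=O)(=O)C(F)(F)F)=CC2
F4 | step 6 | (6S)-1,1,9-trimethyl-3-(2-methylpropoxy)spiro[5.5]undeca-3,8-dien-5-one | O=C1C=C(OCC(C)C)CC(C)(C)[C@@]12CCC(C)=CC2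
F5 | step 11 | (2R,6R,8R,9R)-2,8-dibromo-9-chloro-1,1,9-trimethyl-5-methylidenespiro[5.5]undecan-3-ol, mixture of C3 epimers | C=C1CC(O)[C@H](Br)C(C)(C)[C@@]12CC[C@@](C)(Cl)[C@H](Br)C2
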